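**Plan**

Ring letters: the upper epicatechin unit has rings A (phloroglucinol), C (pyran) and B (catechol). The lower epigallocatechin unit has rings D (phloroglucinol), F (pyran) and E (pyrogallol). The target is epicatechin-(4β→6)-epigallocatechin 3,3'-di-O-gallate, with 2R,3R in both units.
Cuts, in retrosynthetic order: the benzyl and bromine masks; the interflavan bond C4(ring C)–C6(ring D); the two galloyl C–O ester bonds at O3 (ring F) and O3' (ring E); the O1–C2 bond of ring F, which contracts ring F to the furan ring of a 2-benzylbenzofuran; the benzylic carbon of that benzofuran, back to an aurone aldol pair.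
Enabling feature: ring D carries oxygen at C5, C7 and C8a, all ortho or para to C4a, so C4 can end an o-quinone methide. C2 lies between ring E and C3 and enolises once C3 is a carbonyl. O1 and C2 are then the ends of a 1-oxatriene that closes to ring F.
Forward order: aurone condensation joins rings D and E through a five-membered ring; deoxygenation gives the benzofuran; oxidative ring expansion gives the racemic flavan-3-one; then hydrogenation with dynamic kinetic resolution, Br to OH, double galloylation, C8 bromination, coupling with a bromine-capped epicatechin C4 electrophile, and global hydrogenolysis.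
Stereochemistry: C2 and C3 of ring F come from the catalyst-controlled dynamic kinetic resolution, cis because hydride arrives anti to ring E. C2 and C3 of ring C come from (−)-epicatechin. C4 comes from attack anti to the 3-OH (4β). The 4→6 regiochemistry comes from the bromine caps.

Key step: step 5

Assumption: 3-bromo-4,5-dihydroxybenzaldehyde, 4,6-dihydroxybenzofuran-3(2H)-one, 3,4,5-tris(benzyloxy)benzoic acid and (−)-epicatechin are purchased, and DMDO is used as a titrated acetone solution.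

**Step 1**
Reactants: 1 3-bromo-4,5-dihydroxybenzaldehyde
Product: 2 3-bromo-4,5-bis(benzyloxy)benzaldehyde
Conditions: BnBr (2.3 equiv), K2CO3, DMF, 60 °C
Reagents that add atoms: benzyl bromide BrCc1ccccc1
Why: Williamson ether synthesis protects the two phenols, and the bromine stays as the mask of the later 3'-OH, which sets this one oxygen of ring E apart from the other two.

**Step 2**
Reactants: 3 4,6-dihydroxybenzofuran-3(2H)-one
Product: 4 4,6-bis(benzyloxy)benzofuran-3(2H)-one
Conditions: BnBr (2.1 equiv), K2CO3, DMF, rt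
Reagents that add atoms: benzyl bromide BrCc1ccccc1
Why: Williamson ether synthesis with a weak base and a near-stoichiometric amount of halide should alkylate the two acidic phenols ahead of the C2 methylene.

**Step 3**
Reactants: 2 3-bromo-4,5-bis(benzyloxy)benzaldehyde, 4 4,6-bis(benzyloxy)benzofuran-3(2H)-one
Product: 5 (Z)-4,6-bis(benzyloxy)-2-[3-bromo-4,5-bis(benzyloxy)benzylidene]benzofuran-3(2H)-one
Conditions: basic Al2O3, CH2Cl2, rt
Reagents that add atoms: none
Why: The aldol condensation of a coumaranone with an aryl aldehyde (the standard aurone synthesis) joins all carbons of the lower unit and should give the more stable Z isomer.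

**Step 4**
Reactants: 5 (Z)-4,6-bis(benzyloxy)-2-[3-bromo-4,5-bis(benzyloxy)benzylidene]benzofuran-3(2H)-one
Product: 7 4,6-bis(benzyloxy)-2-[3-bromo-4,5-bis(benzyloxy)benzyl]benzofuran, via allylic alcohol 6 (not isolated)
Conditions: NaBH4, CeCl3·7H2O, THF–MeOH, 0 °C; crude, Et3SiH (1.05 equiv), CF3CO2H, CH2Cl2, −40 to 0 °C
Reagents that add atoms: none
Why: Luche 1,2-reduction gives 6, whose hydroxyl ionises in acid to a cation shared by the trioxygenated benzylic C3 and the exocyclic carbon, and ionic hydrogenation with Et3SiH followed by acid-catalysed double-bond shift ends in the aromatic benzofuran as the thermodynamic sink.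

**Step 5**
Reactants: 7 4,6-bis(benzyloxy)-2-[3-bromo-4,5-bis(benzyloxy)benzyl]benzofuran
Product: 12 racemic 5,7-bis(benzyloxy)-2-[3-bromo-4,5-bis(benzyloxy)phenyl]chroman-3-one, via benzofuran epoxide 8 (not isolated), via quinone methide ketone 9 (not isolated), via quinone methide dienol 10 (not isolated), via chromenol 11 (not isolated)
Conditions: DMDO (1.05 equiv, acetone), 4 Å MS, CH2Cl2, −78 to −20 °C; then Et3N (0.1 equiv), −20 °C to rt, N2
Reagents that add atoms: dimethyldioxirane CC1(C)OO1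
Why: Proposed new method: DMDO should epoxidise the C2=C3 enol-ether bond of the furan ring, the most electron-rich π bond of 7, to give 8. C3 of 8 is benzylic to ring D, which carries oxygen at both ortho positions and at the para position, so the C3–O bond heterolyses and the C2 alkoxide collapses to a ketone with release of the ring oxygen; this epoxide to o-quinone methide valence isomerisation is known for benzofuran epoxides and leaves the acyl group of 9 on the side of the former ring oxygen. The CH2 of 9 lies between the new ketone and ring E, so Et3N enolises it to the 1-oxatriene 10, and a thermal disrotatory oxa-6π electrocyclisation (the closing event of the aryl propargyl ether route to 2H-chromenes, the closest known reaction type) bonds the quinone methide oxygen to the former exocyclic carbon, restores the aromaticity of ring D and closes the six-membered ring F in 11, whose enol tautomerises to 12. The net change is insertion of the exocyclic benzylic carbon between O1 and the old furan C2, a one-atom ring expansion that also places the C3 oxygen and the C4 methylene. The only new stereocentre, C2, forms without control and is deliberately left racemic, because it stays labile beside the ketone and is settled together with C3 in step 6. The step needs chemoselective mono-oxidation (one equivalent of DMDO at low temperature, arenes and benzyl ethers reacting far more slowly), C3–O instead of C2–O opening of 8 (secured by the phloroglucinol pattern of ring D, which should outrun the 1,2-hydride shift to a coumaranone) and the absence of water or other nucleophiles that would add to C4 of 9 (sieves, aprotic medium).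

**Step 6**
Reactants: 12 racemic 5,7-bis(benzyloxy)-2-[3-bromo-4,5-bis(benzyloxy)phenyl]chroman-3-one
Product: 13 (2R,3R)-5,7-bis(benzyloxy)-2-[3-bromo-4,5-bis(benzyloxy)phenyl]chroman-3-ol
Conditions: RuCl2[(R)-Xyl-SDP][(S,S)-DPEN] (1 mol %), KOtBu (0.2 equiv), H2 (50 atm), iPrOH–toluene, rt
Reagents that add atoms: none
Why: This is a Noyori-type asymmetric hydrogenation under dynamic kinetic resolution, known for racemic α-aryl and α-aryloxy cyclic ketones: KOtBu racemises C2 through the enolate, the catalyst should reduce the (2R)-ketone faster and deliver hydride to the face of C3 anti to ring E, setting C2 and C3 cis as 2R,3R, and the mirror-image catalyst is used if the sense of induction proves opposite.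

**Step 7**
Reactants: 13 (2R,3R)-5,7-bis(benzyloxy)-2-[3-bromo-4,5-bis(benzyloxy)phenyl]chroman-3-ol
Product: 14 (2R,3R)-5,7-bis(benzyloxy)-2-[3,4-bis(benzyloxy)-5-hydroxyphenyl]chroman-3-ol
Conditions: Pd2(dba)3 (2 mol %), tBuXPhos (8 mol %), KOH (4 equiv), 1,4-dioxane–H2O, 100 °C; mildly acidic work-up
Reagents that add atoms: potassium hydroxide [K+].[OH-]
Why: Palladium-catalysed hydroxylation of an aryl bromide (Buchwald–Hartwig-type C–O coupling with hydroxide) unmasks the 3'-OH at a stage where only benzyl ethers and one secondary alcohol are present and neither stereocentre is base-labile.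

**Step 8**
Reactants: 14 (2R,3R)-5,7-bis(benzyloxy)-2-[3,4-bis(benzyloxy)-5-hydroxyphenyl]chroman-3-ol, 15 3,4,5-tris(benzyloxy)benzoic acid (2.5 equiv)
Product: 16 5,7,4',5'-tetra-O-benzyl-(−)-epigallocatechin 3,3'-bis[3,4,5-tris(benzyloxy)benzoate]
Conditions: DCC, DMAP, CH2Cl2, rt
Reagents that add atoms: none
Why: Steglich esterification acylates the only two free hydroxyls (the axial 3-OH and the 3'-phenol) in one operation without touching a stereocentre.

**Step 9**
Reactants: 16 5,7,4',5'-tetra-O-benzyl-(−)-epigallocatechin 3,3'-bis[3,4,5-tris(benzyloxy)benzoate]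
Product: 17 8-bromo derivative of 16
Conditions: NBS (1.0 equiv), CH2Cl2, −78 to 0 °C
Reagents that add atoms: N-bromosuccinimide O=C1CCC(=O)N1Br
Why: Electrophilic aromatic bromination of 5,7-di-O-benzylflavans goes to C8, the more accessible of the two activated positions of ring D, so C6 remains the only nucleophilic carbon.

**Step 10**
Reactants: 18 (−)-epicatechin
Product: 19 5,7,3',4'-tetra-O-benzyl-(−)-epicatechin
Conditions: BnBr (4.4 equiv), K2CO3, DMF, 0 °C to rt
Reagents that add atoms: benzyl bromide BrCc1ccccc1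
Why: Williamson ether synthesis at low temperature protects the four phenols, leaves the secondary 3-OH free and avoids base-induced epimerisation at C2.

**Step 11**
Reactants: 19 5,7,3',4'-tetra-O-benzyl-(−)-epicatechin
Product: 20 5,7,3',4'-tetra-O-benzyl-4β-(2-ethoxyethoxy)epicatechin
Conditions: DDQ (2 equiv), 2-ethoxyethanol, CH2Cl2, rt
Reagents that add atoms: 2-ethoxyethanol CCOCCO
Why: DDQ benzylic oxidation abstracts hydride from C4 (activated by ring A), and the alcohol traps the cation on the face anti to the axial 3-OH, giving the 4β-ether.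

**Step 12**
Reactants: 20 5,7,3',4'-tetra-O-benzyl-4β-(2-ethoxyethoxy)epicatechin
Product: 21 6,8-dibromo-5,7,3',4'-tetra-O-benzyl-4β-(2-ethoxyethoxy)epicatechin
Conditions: NBS (2.1 equiv), CH2Cl2, −78 °C to rt
Reagents that add atoms: N-bromosuccinimide O=C1CCC(=O)N1Br
Why: Double electrophilic aromatic bromination fills both free positions of ring A, the most activated arene, so that the electrophile cannot condense with itself.

**Step 13**
Reactants: 17 8-bromo derivative of 16, 21 6,8-dibromo-5,7,3',4'-tetra-O-benzyl-4β-(2-ethoxyethoxy)epicatechin (1.2 equiv)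
Product: 22 fully protected tribromo dimer with the 4β→6 bond
Conditions: TMSOTf (0.2 equiv), 4 Å MS, CH2Cl2, −40 to 0 °C
Reagents that add atoms: none
Why: This is the biomimetic Friedel–Crafts condensation of a flavan-4-yl cation with a flavan nucleophile under halogen capping: C6 of ring D is the only open activated position, and it attacks C4 anti to the 3-OH to set the 3,4-trans (4β) centre.

**Step 14**
Reactants: 22 fully protected tribromo dimer with the 4β→6 bond
Product: 23 epicatechin-(4β→6)-epigallocatechin 3,3'-di-O-gallate (target)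
Conditions: H2 (1 atm), Pd(OH)2/C, NaOAc (3 equiv), THF–MeOH–H2O, rt
Reagents that add atoms: none
Why: Catalytic hydrogenolysis removes the fourteen benzyl ethers and hydrodehalogenates the three aryl bromides in one step, and the acetate buffer keeps the medium weakly acidic so that the interflavan bond, the aryl gallate and C2 of ring F are not disturbed.

**Compound list**

1 | 3-bromo-4,5-dihydroxybenzaldehyde | O=Cc1cc(O)c(O)c(Br)c1 | starting material
2 | 3-bromo-4,5-bis(benzyloxy)benzaldehyde | O=Cc1cc(Br)c(OCc6ccccc6)c(OCc6ccccc6)c1 | intermediate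
3 | 4,6-dihydroxybenzofuran-3(2H)-one | O=C1COc2cc(O)cc(O)c12 | starting material
4 | 4,6-bis(benzyloxy)benzofuran-3(2H)-one | O=C1COc2cc(OCc6ccccc6)cc(OCc6ccccc6)c12 | intermediate
5 | (Z)-4,6-bis(benzyloxy)-2-[3-bromo-4,5-bis(benzyloxy)benzylidene]benzofuran-3(2H)-one (aurone) | O=C1c2c(OCc6ccccc6)cc(OCc6ccccc6)cc2O/C1=C\c1cc(Br)c(OCc6ccccc6)c(OCc6ccccc6)c1 | intermediate
6 | racemic (Z)-4,6-bis(benzyloxy)-2-[3-bromo-4,5-bis(benzyloxy)benzylidene]-2,3-dihydrobenzofuran-3-ol | OC1c2c(OCc6ccccc6)cc(OCc6ccccc6)cc2O/C1=C\c1cc(Br)c(OCc6ccccc6)c(OCc6ccccc6)c1 | intermediate (not isolated)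
7 | 4,6-bis(benzyloxy)-2-[3-bromo-4,5-bis(benzyloxy)benzyl]benzofuran | Brc1cc(Cc2cc3c(OCc6ccccc6)cc(OCc6ccccc6)cc3o2)cc(OCc6ccccc6)c1OCc6ccccc6 | intermediate
8 | racemic 2,3-epoxide of 7 (oxygen bridging C2 and C3 of the furan ring) | Brc1cc(CC23OC2c2c(OCc6ccccc6)cc(OCc6ccccc6)cc2O3)cc(OCc6ccccc6)c1OCc6ccccc6 | intermediate (not isolated)
9 | (Z)-3,5-bis(benzyloxy)-6-{3-[3-bromo-4,5-bis(benzyloxy)phenyl]-2-oxopropylidene}cyclohexa-2,4-dien-1-one | O=C(Cc1cc(Br)c(OCc6ccccc6)c(OCc6ccccc6)c1)/C=C1\C(=O)C=C(OCc6ccccc6)C=C1OCc6ccccc6 | intermediate (not isolated)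
10 | enol of 9, 3,5-bis(benzyloxy)-6-{3-[3-bromo-4,5-bis(benzyloxy)phenyl]-2-hydroxyprop-2-enylidene}cyclohexa-2,4-dien-1-one | OC(=Cc1cc(Br)c(OCc6ccccc6)c(OCc6ccccc6)c1)/C=C1\C(=O)C=C(OCc6ccccc6)C=C1OCc6ccccc6 | intermediate (not isolated)
11 | racemic 5,7-bis(benzyloxy)-2-[3-bromo-4,5-bis(benzyloxy)phenyl]-2H-chromen-3-ol | Brc1cc(C2Oc3cc(OCc6ccccc6)cc(OCc6ccccc6)c3C=C2O)cc(OCc6ccccc6)c1OCc6ccccc6 | intermediate (not isolated)
12 | racemic 5,7-bis(benzyloxy)-2-[3-bromo-4,5-bis(benzyloxy)phenyl]chroman-3-one | Brc1cc(C2Oc3cc(OCc6ccccc6)cc(OCc6ccccc6)c3CC2=O)cc(OCc6ccccc6)c1OCc6ccccc6 | intermediate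
13 | (2R,3R)-5,7-bis(benzyloxy)-2-[3-bromo-4,5-bis(benzyloxy)phenyl]chroman-3-ol (2,3-cis) | Brc1cc([C@H]2Oc3cc(OCc6ccccc6)cc(OCc6ccccc6)c3C[C@H]2O)cc(OCc6ccccc6)c1OCc6ccccc6 | intermediate
14 | (2R,3R)-5,7-bis(benzyloxy)-2-[3,4-bis(benzyloxy)-5-hydroxyphenyl]chroman-3-ol | Oc1cc([C@H]2Oc3cc(OCc6ccccc6)cc(OCc6ccccc6)c3C[C@H]2O)cc(OCc6ccccc6)c1OCc6ccccc6 | intermediate
15 | 3,4,5-tris(benzyloxy)benzoic acid | OC(=O)c1cc(OCc6ccccc6)c(OCc6ccccc6)c(OCc6ccccc6)c1 | starting material
16 | 5,7,4',5'-tetra-O-benzyl-(−)-epigallocatechin 3,3'-bis[3,4,5-tris(benzyloxy)benzoate] | O=C(Oc1cc([C@H]2Oc3cc(OCc6ccccc6)cc(OCc6ccccc6)c3C[C@H]2OC(=O)c2cc(OCc6ccccc6)c(OCc6ccccc6)c(OCc6ccccc6)c2)cc(OCc6ccccc6)c1OCc6ccccc6)c1cc(OCc6ccccc6)c(OCc6ccccc6)c(OCc6ccccc6)c1 | intermediate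
17 | 8-bromo derivative of 16 | O=C(Oc1cc([C@H]2Oc3c(Br)c(OCc6ccccc6)cc(OCc6ccccc6)c3C[C@H]2OC(=O)c2cc(OCc6ccccc6)c(OCc6ccccc6)c(OCc6ccccc6)c2)cc(OCc6ccccc6)c1OCc6ccccc6)c1cc(OCc6ccccc6)c(OCc6ccccc6)c(OCc6ccccc6)c1 | intermediate
18 | (−)-epicatechin (2R,3R) | C1c2c(O)cc(O)cc2O[C@H](c2ccc(O)c(O)c2)[C@@H]1O | starting material
19 | 5,7,3',4'-tetra-O-benzyl-(−)-epicatechin | C1c2c(OCc6ccccc6)cc(OCc6ccccc6)cc2O[C@H](c2ccc(OCc6ccccc6)c(OCc6ccccc6)c2)[C@@H]1O | intermediate
20 | 5,7,3',4'-tetra-O-benzyl-4β-(2-ethoxyethoxy)epicatechin (3,4-trans) | CCOCCO[C@H]1c2c(OCc6ccccc6)cc(OCc6ccccc6)cc2O[C@H](c2ccc(OCc6ccccc6)c(OCc6ccccc6)c2)[C@@H]1O | intermediate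
21 | 6,8-dibromo-5,7,3',4'-tetra-O-benzyl-4β-(2-ethoxyethoxy)epicatechin | CCOCCO[C@H]1c2c(OCc6ccccc6)c(Br)c(OCc6ccccc6)c(Br)c2O[C@H](c2ccc(OCc6ccccc6)c(OCc6ccccc6)c2)[C@@H]1O | intermediate
22 | protected dimer: 6,8-dibromo-tetra-O-benzylepicatechin-(4β→6)-8-bromo-tetra-O-benzylepigallocatechin 3,3'-bis[3,4,5-tris(benzyloxy)benzoate] | O=C(Oc1cc([C@H]2Oc3c(Br)c(OCc6ccccc6)c([C@H]4c5c(OCc6ccccc6)c(Br)c(OCc6ccccc6)c(Br)c5O[C@H](c5ccc(OCc6ccccc6)c(OCc6ccccc6)c5)[C@@H]4O)c(OCc6ccccc6)c3C[C@H]2OC(=O)c2cc(OCc6ccccc6)c(OCc6ccccc6)c(OCc6ccccc6)c2)cc(OCc6ccccc6)c1OCc6ccccc6)c1cc(OCc6ccccc6)c(OCc6ccccc6)c(OCc6ccccc6)c1 | intermediate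
23 | epicatechin-(4β→6)-epigallocatechin 3,3'-di-O-gallate | O=C(Oc1cc([C@H]2Oc3cc(O)c([C@H]4c5c(O)cc(O)cc5O[C@H](c5ccc(O)c(O)c5)[C@@H]4O)c(O)c3C[C@H]2OC(=O)c2cc(O)c(O)c(O)c2)cc(O)c1O)c1cc(O)c(O)c(O)c1 | target

**Count**

Total step count: 14.
Longest linear sequence: 10 steps (1, 3, 4, 5, 6, 7, 8, 9, 13, 14).

**Steps most likely to fail**

**Step 5 (labelled step).** The epoxide may rearrange by a 1,2-shift of hydride or benzyl. The quinone methide may also dimerise or take up water faster than it enolises, or the enol product may be over-oxidised.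

The fallback uses known chemistry, sets out from 2 and returns at 12:
- CH2=CHMgBr (THF, 0 °C) would add to 2 to give the racemic allylic alcohol 1-[3-bromo-4,5-bis(benzyloxy)phenyl]prop-2-en-1-ol F1.
- Acid-catalysed Friedel–Crafts allylation of purchased 3,5-bis(benzyloxy)phenol with it (H2SO4 on SiO2, CH2Cl2) would give the (E)-2-cinnamylphenol F2.
- DDQ cyclodehydrogenation (benzene, reflux) would give the racemic flav-3-ene F3.
- Hydroboration–oxidation (BH3·THF; NaOH, H2O2) would give the racemic 2,3-trans-flavan-3-ol F4.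
- Dess–Martin oxidation of F4 gives 12.

**Step 6.** Racemisation at C2 may be slow relative to reduction, enantioface discrimination may be poor on a ketone that carries no aryl group on the carbonyl carbon, or the enolate may decompose under base.

The fallback replaces asymmetric catalysis by resolution, sets out from 12 and returns at 13. LiBH(s-Bu)3 (THF, −78 °C) attacks anti to ring E and would give the racemic cis alcohol, that is 13 together with its enantiomer, the (2S,3S)-alcohol F5. The two are separated by preparative chromatography on a chiral stationary phase, and F5 is returned to 12 by Dess–Martin oxidation.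

**Step 13.** Ionisation of the doubly brominated electrophile may be sluggish, and attack by a C6 position crowded by two benzyloxy groups and two bulky gallates may be slow. The cation would then be lost by elimination or by recapture of the alcohol.

The fallback couples first with a slimmer nucleophile and acylates afterwards. It sets out from 14 and 21 and returns at 23:
- TBSCl and imidazole (DMF) would convert 14 into the bis(silyl ether) F6.
- NBS (CH2Cl2, −78 °C) would convert F6 into the 8-bromide F7.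
- TMSOTf-catalysed condensation of F7 with 21 would give the silylated dimer F8.
- Benzyl chloroformate and DMAP would protect its upper 3-OH as the benzyl carbonate F9.
- HF·pyridine would free the lower 3-OH and 3'-OH to give the diol F10.
- DCC and DMAP with 15 would give the digallate carbonate F11.
- The conditions of step 14 would cleave all benzyl groups, the carbonate and the bromines of F11 to give 23.

**Further compounds**

F1 | step 5 | racemic 1-[3-bromo-4,5-bis(benzyloxy)phenyl]prop-2-en-1-ol | C=CC(O)c1cc(Br)c(OCc6ccccc6)c(OCc6ccccc6)c1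
F2 | step 5 | (E)-3,5-bis(benzyloxy)-2-{3-[3-bromo-4,5-bis(benzyloxy)phenyl]allyl}phenol | Oc1cc(OCc6ccccc6)cc(OCc6ccccc6)c1C/C=C/c1cc(Br)c(OCc6ccccc6)c(OCc6ccccc6)c1
F3 | step 5 | racemic 5,7-bis(benzyloxy)-2-[3-bromo-4,5-bis(benzyloxy)phenyl]-2H-chromene | Brc1cc(C2Oc3cc(OCc6ccccc6)cc(OCc6ccccc6)c3C=C2)cc(OCc6ccccc6)c1OCc6ccccc6
F4 | step 5 | racemic 2,3-trans-5,7-bis(benzyloxy)-2-[3-bromo-4,5-bis(benzyloxy)phenyl]chroman-3-ol (the 2R,3S enantiomer drawn) | Brc1cc([C@H]2Oc3cc(OCc6ccccc6)cc(OCc6ccccc6)c3C[C@@H]2O)cc(OCc6ccccc6)c1OCc6ccccc6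
F5 | step 6 | (2S,3S)-5,7-bis(benzyloxy)-2-[3-bromo-4,5-bis(benzyloxy)phenyl]chroman-3-ol (enantiomer of 13) | Brc1cc([C@@H]2Oc3cc(OCc6ccccc6)cc(OCc6ccccc6)c3C[C@@H]2O)cc(OCc6ccccc6)c1OCc6ccccc6
F6 | step 13 | 3,3'-bis(tert-butyldimethylsilyl) ether of 14 | CC(C)(C)[Si](C)(C)Oc1cc([C@H]2Oc3cc(OCc6ccccc6)cc(OCc6ccccc6)c3C[C@H]2O[Si](C)(C)C(C)(C)C)cc(OCc6ccccc6)c1OCc6ccccc6
F7 | step 13 | 8-bromo derivative of F6 | CC(C)(C)[Si](C)(C)Oc1cc([C@H]2Oc3c(Br)c(OCc6ccccc6)cc(OCc6ccccc6)c3C[C@H]2O[Si](C)(C)C(C)(C)C)cc(OCc6ccccc6)c1OCc6ccccc6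
F8 | step 13 | 4β→6 dimer from F7 and 21, upper 3-OH free | CC(C)(C)[Si](C)(C)Oc1cc([C@H]2Oc3c(Br)c(OCc6ccccc6)c([C@H]4c5c(OCc6ccccc6)c(Br)c(OCc6ccccc6)c(Br)c5O[C@H](c5ccc(OCc6ccccc6)c(OCc6ccccc6)c5)[C@@H]4O)c(OCc6ccccc6)c3C[C@H]2O[Si](C)(C)C(C)(C)C)cc(OCc6ccccc6)c1OCc6ccccc6
F9 | step 13 | upper 3-O-benzyloxycarbonyl derivative of F8 | CC(C)(C)[Si](C)(C)Oc1cc([C@H]2Oc3c(Br)c(OCc6ccccc6)c([C@H]4c5c(OCc6ccccc6)c(Br)c(OCc6ccccc6)c(Br)c5O[C@H](c5ccc(OCc6ccccc6)c(OCc6ccccc6)c5)[C@@H]4OC(=O)OCc6ccccc6)c(OCc6ccccc6)c3C[C@H]2O[Si](C)(C)C(C)(C)C)cc(OCc6ccccc6)c1OCc6ccccc6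
F10 | step 13 | desilylated dimer with free lower 3-OH and 3'-OH | Oc1cc([C@H]2Oc3c(Br)c(OCc6ccccc6)c([C@H]4c5c(OCc6ccccc6)c(Br)c(OCc6ccccc6)c(Br)c5O[C@H](c5ccc(OCc6ccccc6)c(OCc6ccccc6)c5)[C@@H]4OC(=O)OCc6ccccc6)c(OCc6ccccc6)c3C[C@H]2O)cc(OCc6ccccc6)c1OCc6ccccc6
F11 | step 13 | upper 3-O-benzyloxycarbonyl analogue of 22 | O=C(Oc1cc([C@H]2Oc3c(Br)c(OCc6ccccc6)c([C@H]4c5c(OCc6ccccc6)c(Br)c(OCc6ccccc6)c(Br)c5O[C@H](c5ccc(OCc6ccccc6)c(OCc6ccccc6)c5)[C@@H]4OC(=O)OCc6ccccc6)c(OCc6ccccc6)c3C[C@H]2OC(=O)c2cc(OCc6ccccc6)c(OCc6ccccc6)c(OCc6ccccc6)c2)cc(OCc6ccccc6)c1OCc6ccccc6)c1cc(OCc6ccccc6)c(OCc6ccccc6)c(OCc6ccccc6)c1
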